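The easy step came first: I subtracted each reading of left-handed product from the whole charge and called the remainder the gap.

| flask | left-handed substrate | right-handed substrate | gas | catalyst | remark | time |
|---|---|---|---|---|---|---|
| beta | 1.2 M | 1.2 M | 180 mM (held) | 16 mM | run made earlier |  |
| gamma | 1.2 M | 1.2 M | 180 mM (held) | 62 mM | run made earlier |  |
| flask | 1.2 M | 1.2 M | 180 mM (held) | 31 mM |  | 5.0 d |

| run | time / d | left-handed product / % |
|---|---|---|
| beta | 0.833 | 51 |
| beta | 1.67 | 62 |
| beta | 2.50 | 67 |
| beta | 3.00 | 73 |
| beta | 4.00 | 76 |
| beta | 5.00 | 81 |
| gamma | 0.333 | 51 |
| gamma | 1.04 | 62 |
| gamma | 1.67 | 64 |
| gamma | 2.50 | 72 |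
| gamma | 4.00 | 76 |
| gamma | 5.00 | 78 |

(readings scatter by 2 percentage points)

- catalyst is single-handed; left-handed substrate and right-handed substrate are mirror images of each other, charged as a racemate, each of them at the stated concentration
- the analysis behind the earlier runs scatters by 2 percentage points, standard deviation
- at the start none of the gas is in solution

- west: doubling the transfer coefficient of the gas, all else as stated
- north-east: doubling the amount of catalyst, all else as stated
- north-west: doubling the saturation concentration of gas, all else as stated

- the left-handed product standing at 5.0 d, as a percentage of the left-handed substrate and right-handed substrate together charged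
- the change that raises the amount of left-handed product at 5.0 d, in percent of the left-handed substrate and right-handed substrate together charged most ("none" if none brings more than 2 percentage points) (west / north-east / north-west / none)
- amount of left-handed product at 5.0 d, in percent of the left-handed substrate and right-handed substrate together charged, after north-west

Left-handed substrate was 50.0% of the charge, but beta reached 81%. So right-handed substrate had to feed in, as in a dynamic kinetic resolution. At 1.67 d the gap stood at 38.0% in beta and 36.0% in gamma, though gamma had 3.88 times the catalyst. From there the gap fell at 0.178 d⁻¹, averaged over both runs. That is a gap half-life of 3.89 d, the time in which the gap halves.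

The flask, with 31 mM of catalyst, lay between the runs. So I started it from a gap of 37.0% and reckoned 79.5% at 5.0 d. At that time gamma's gap read 22.0% and beta's 19.0%, so in these readings more catalyst had not narrowed it. I therefore expected no gain of 2 percentage points from north-east, assumed the same of the two gas changes, and reckoned about 79.5% after north-west.

The forecast gave 80%, none and 80.5%, holding that “uncatalysed racemisation is rate-limiting”.

The flask gave 81.7%, none and 79.6%.

    left-handed substrate ⇌ right-handed substrate (k = 0.0110 h⁻¹)
    reagent + catalyst + right-handed substrate → catalyst + right-handed product (k = 0.380 M⁻² h⁻¹)
    reagent + catalyst + left-handed substrate → catalyst + left-handed product (k = 61.0 M⁻² h⁻¹)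
    gas ⇌ reagent, rate k4*(csat - [reagent]) (kL = 4.70 h⁻¹)

Between 2.50 d and 5.00 d the flask's gap fell with a half-life of 3.60 d, against my 3.89 d, and that is longer than the 2.6 d forward half-life of left-handed substrate turning into right-handed substrate, a step whose way back has the same constant. Of the flask's gap at 5.00 d, 11.3% was right-handed substrate, 0.370% left-handed substrate and 6.56% right-handed product, which the runs did not read.

For the neighbour flask read at 3.0 d, the gap half-life gave 70.8%. The computed reading there was 73.4%.

All runs are simulated from invented constants; the scatter is artificial.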